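The dihydropyranone ring (O1, C2, C3, C4, C4a, C8a in flavanone-type numbering) is cut at C4–C4a and O1–C8a. Its C4a=C8a vinylogous-ester unit is the enol of a cage ketone, so the ring is made by inserting that C=C into the acyl–oxygen bond of (S)-4-phenyloxetan-2-one: a two-atom ring expansion of a β-lactone that brings C2 from the chiral pool and forms both ring bonds in one operation. The precursor is a tricyclic keto alcohol, a bicyclo[2.2.2]octanedione fused to an oxolane, obtained by oxidative dearomatization of a dimethylphloroglucinol ester with prenol, intramolecular Diels–Alder reaction and loss of the blocking ester.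

Key step: step 5

Remark on locants: the cage compounds are described with flavanone-type locants of the target, O1, C2 (CHPh), C3, C4 (C=O), C4a, C5 (bridgehead C–OH), C6 (C(CH3)–O), C7 (C=O), C8 (bridgehead C–CH3), C8a, and C1' (OCH2), C2' (CH), C3' (C(CH3)2) for the former prenyl unit; the target is (2S,5R,6S,8R,2'R).

Step 2 is written for the aryl-λ3-iodane enantiomer that directs prenol to the ortho-carbon face giving (3S)-4.

Step 1
Reactants: 1 methyl 2,4,6-trihydroxybenzoate
Product: 2 methyl 2,4,6-trihydroxy-3,5-dimethylbenzoate
Conditions: NaOMe (2.2 equiv), MeI (2.2 equiv), MeOH, 0 °C to 23 °C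
Reagents that add atoms: iodomethane, CI
Why: Twofold C-methylation of the phloroglucinolate (alkylation of a vinylogous β-dicarbonyl enolate, C-selective in a protic solvent) at the two free ring carbons, the ester occupying the third; no stereocenter is formed.

Step 2
Reactants: 2 methyl 2,4,6-trihydroxy-3,5-dimethylbenzoate; 3 3-methylbut-2-en-1-ol (prenol)
Product: 5 cage enol β-keto ester (tricycle of the target with OH on C8a and CO2CH3 on C4a; 5R,6S,8R,2'R), via prenyloxy dienone 4 (not isolated)
Conditions: C2-symmetric ArI(OAc)2 [Ar = 2,6-bis{[1-(mesitylamino)-1-oxopropan-2-yl]oxy}phenyl] (1.1 equiv; one antipode, chosen for (3S)-4), 3 (10 equiv), CH2Cl2, −40 to 0 °C; then PhMe, 110 °C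
Reagents that add atoms: none
Why: Alkoxylative oxidative dearomatization of the phenol by a chiral aryl-λ3-iodane (ligand exchange at trivalent iodine, then attack of prenol at one of the two enantiotopic faces of either methyl-bearing ortho carbon, the ester-bearing para carbon being deactivated) should set C6 under reagent control, and the resulting 2,4-cyclohexadienone then undergoes an intramolecular Diels–Alder reaction in which the three-atom ether tether forces the prenyl CH onto C5 and C(CH3)2 onto C8 on the face carrying the ether oxygen, so that C5, C8 and C2' follow from C6.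

Step 3
Reactants: 5 cage enol β-keto ester
Product: 6 cage keto alcohol (tricycle with C8a=O, C4aH2, C7=O and bridgehead C5–OH; 5S,6S,8R,2'R, the C5 descriptor changing by priority only)
Conditions: LiCl (3 equiv), H2O (2 equiv), DMSO, 130 °C
Reagents that add atoms: none
Why: Krapcho dealkoxycarbonylation, in which chloride demethylates the enolized β-keto ester by SN2 attack and the carboxylate loses CO2 under neutral conditions, should leave the base-sensitive tertiary β-hydroxy ketone and all four stereocenters untouched.

Step 4
Reactants: 7 (3S)-3-hydroxy-3-phenylpropanoic acid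
Product: 8 (4S)-4-phenyloxetan-2-one
Conditions: PhSO2Cl (1.5 equiv), pyridine, 0 °C
Reagents that add atoms: none
Why: β-Lactonization by carboxyl activation (mixed carboxylic–sulfonic anhydride, then attack of the hydroxyl on the activated carbonyl) breaks no bond at the carbinol carbon and therefore retains the S configuration.

Step 5
Reactants: 6 cage keto alcohol; 8 (4S)-4-phenyloxetan-2-one
Product: 10 target CNP0322161.1 (2S,5R,6S,8R,2'R), via hydroxy diketone 9 (not isolated)
Conditions: LiN(SiMe3)2 (3.1 equiv), THF, −78 °C; 8 (1.3 equiv), −78 to −30 °C; AcOH; then camphor-10-sulfonic acid (0.1 equiv), 4 Å MS, CH2Cl2, 23 °C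
Reagents that add atoms: none
Why: LiN(SiMe3)2 converts 6 into its alkoxide–enolate dianion, whose only enolizable position is C4a because C8 is quaternary, and this hard lithium enolate attacks the strained lactone carbonyl of 8 (Claisen-type acylation with acyl–oxygen cleavage), releasing the C2 alkoxide and giving β-diketone 9. Under mild acid the liberated hydroxyl adds to the C8a carbonyl (6-exo-trig hemiketalization) and loss of water gives the vinylogous ester, so that the C4a=C8a unit has formally inserted into the C(=O)–O bond of the four-membered ring, a ring expansion by two atoms in which all four lactone ring atoms (O1, C2, C3, C4) are kept. The closest known reaction types are the acyl–oxygen opening of β-lactones by ester enolates and phosphonate carbanions and the acid-catalysed cyclodehydration of δ-hydroxy-β-diketones to 2,3-dihydro-4H-pyran-4-ones. No new stereocenter is created: C2 comes from the lactone with retention, since neither stage breaks a bond at the carbinol carbon, and the cage centres are spectators. The step needs acyl rather than benzylic alkyl–oxygen attack on 8, C- rather than O-acylation, and ring closure without β-elimination of the benzylic hydroxyl; the hard lithium counter-ion at low temperature, the thermodynamic sink of the β-diketonate and the mild, non-ionizing acid are expected to secure these.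

Compound list
1 | methyl 2,4,6-trihydroxybenzoate | COC(=O)c1c(O)cc(O)cc1O | starting material
2 | methyl 2,4,6-trihydroxy-3,5-dimethylbenzoate | COC(=O)c1c(O)c(C)c(O)c(C)c1O | intermediate
3 | 3-methylbut-2-en-1-ol (prenol) | CC(C)=CCO | starting material
4 | methyl (3S)-2,6-dihydroxy-3,5-dimethyl-3-[(3-methylbut-2-en-1-yl)oxy]-4-oxocyclohexa-1,5-diene-1-carboxylate (prenyloxy dienone) | CC(C)=CCO[C@]1(C)C(=O)C(C)=C(O)C(C(=O)OC)=C1O | intermediate
5 | cage enol β-keto ester: bicyclo[2.2.2]octene with bridgeheads C5 (OH) and C8 (CH3), bridges C4a(CO2CH3)=C8a(OH), C6(CH3)(O)–C7(=O) and C2'H–C3'(CH3)2, and oxolane C5–C6–O–C1'H2–C2'; (5R,6S,8R,2'R) | CC1(C)[C@@H]2CO[C@]3(C)C(=O)[C@@]1(C)C(O)=C(C(=O)OC)[C@]23O | intermediate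
6 | cage keto alcohol: the same tricycle with C8a=O and C4aH2; (5S,6S,8R,2'R) | CC1(C)[C@@H]2CO[C@]3(C)C(=O)[C@@]1(C)C(=O)C[C@]23O | intermediate
7 | (3S)-3-hydroxy-3-phenylpropanoic acid | OC(=O)C[C@H](O)c1ccccc1 | starting material
8 | (4S)-4-phenyloxetan-2-one | O=C1C[C@@H](c2ccccc2)O1 | intermediate
9 | hydroxy diketone: 6 acylated at C4a by (3S)-3-hydroxy-3-phenylpropanoyl, drawn as its C8a enol; (5R,6S,8R,2'R, side chain S) | CC1(C)[C@@H]2CO[C@]3(C)C(=O)[C@@]1(C)C(O)=C(C(=O)C[C@H](O)c4ccccc4)[C@]23O | intermediate
10 | CNP0322161.1, (2S,5R,6S,8R,2'R)-cage-fused 2-phenyl-2,3-dihydro-4H-pyran-4-one | CC1(C)[C@@H]2CO[C@]3(C)C(=O)[C@@]1(C)C1=C(C(=O)C[C@@H](c4ccccc4)O1)[C@]23O | target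

Total step count: 5. Longest linear sequence: 4 steps (steps 1, 2, 3 and 5); step 4 is a one-step side branch.

Steps most likely to fail

Step 5. Excess amide base may enolize lactone 8, the enolate may attack the benzylic carbon instead of the carbonyl, or the cage alkoxide may open by retro-aldol cleavage before C-acylation. The fallback sets out from 6 and changes how the nucleophile is made and protected. Silylation with Me3SiOTf and Et3N in CH2Cl2 should give the bis-silyl derivative F1 (C8a trimethylsilyl enol ether, C5 trimethylsilyl ether). MeLi (1 equiv) in THF at −78 °C would cleave only the enol ether, giving an amide-free lithium monoenolate with the carbinol masked. Acylation by 8, with LiOt-Bu (1 equiv) as proton sink, should give the silyl-protected hydroxy diketone F2. Aqueous HCl in THF then removes the silyl ether and closes the ring through 9, returning to the route at 10.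

Step 2. The chiral iodane may discriminate poorly between the two enantiotopic faces of each methyl-bearing carbon, acetate may transfer in place of prenol, or the cycloaddition may run through the isomeric dienone tautomer. The fallback sets out from 2 and replaces reagent control by a late separation of diastereomers. Oxidation with PhI(OAc)2 and 3 in CH2Cl2 gives dienone 4 together with its enantiomer, ent-dienone F3. Heating gives 5 together with ent-cage ester F4, and Krapcho dealkoxycarbonylation gives 6 together with ent-cage keto alcohol F5. Ring expansion of this racemate with enantiopure 8 proceeds through 9 and the diastereomeric hydroxy diketone F6. It gives 10 and the cage-epimeric diastereomer F7, which are separated by chromatography, so the route is rejoined at 10.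

Step 1. Over-alkylation to dearomatized gem-dimethyl products and O-methylation may erode the twofold C-methylation. The fallback sets out from 1: a double Mannich aminomethylation (aqueous CH2O, Me2NH, EtOH) should give the bis(dimethylaminomethyl) compound F8. Hydrogenolysis of its two benzylic C–N bonds (H2, Pd/C, MeOH) gives the two methyl groups, returning to the route at 2.

Further compounds
F1 | step 5 | bis-silyl derivative of 6 (C8a trimethylsilyl enol ether, C5 trimethylsilyl ether) | CC1(C)[C@@H]2CO[C@]3(C)C(=O)[C@@]1(C)C(O[Si](C)(C)C)=C[C@]23O[Si](C)(C)C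
F2 | step 5 | C5-O-trimethylsilyl derivative of hydroxy diketone 9 | CC1(C)[C@@H]2CO[C@]3(C)C(=O)[C@@]1(C)C(O)=C(C(=O)C[C@H](O)c4ccccc4)[C@]23O[Si](C)(C)C
F3 | step 2 | ent-dienone, (3R)-enantiomer of 4 | CC(C)=CCO[C@@]1(C)C(=O)C(C)=C(O)C(C(=O)OC)=C1O
F4 | step 2 | ent-cage ester, enantiomer of 5 | CC1(C)[C@H]2CO[C@@]3(C)C(=O)[C@]1(C)C(O)=C(C(=O)OC)[C@@]23O
F5 | step 2 | ent-cage keto alcohol, enantiomer of 6 | CC1(C)[C@H]2CO[C@@]3(C)C(=O)[C@]1(C)C(=O)C[C@@]23O
F6 | step 2 | diastereomeric hydroxy diketone (enantiomeric cage, S side chain) | CC1(C)[C@H]2CO[C@@]3(C)C(=O)[C@]1(C)C(O)=C(C(=O)C[C@H](O)c4ccccc4)[C@@]23O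
F7 | step 2 | cage-epimeric diastereomer of 10 (enantiomeric cage, 2S) | CC1(C)[C@H]2CO[C@@]3(C)C(=O)[C@]1(C)C1=C(C(=O)C[C@@H](c4ccccc4)O1)[C@@]23O
F8 | step 1 | methyl 3,5-bis[(dimethylamino)methyl]-2,4,6-trihydroxybenzoate | COC(=O)c1c(O)c(CN(C)C)c(O)c(CN(C)C)c1O
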